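(The earlier runs and the new flask were generated by integration with made-up constants; the scatter is artificial.)

The noon run at 86 °C and the summer run at 80 °C both jump early and then creep, and the flask asked about is the summer run carried on to 8.0 h.

| setting | summer | noon | flask |
|---|---|---|---|
| substrate | 20 mM | 20 mM | 20 mM |
| solid reagent | 0.70 equiv | 0.70 equiv | 0.700 equiv |
| free catalyst | 0.1 mol% | 0.1 mol% | 0.1 mol% |
| temperature | 80 °C | 86 °C | 80 °C |
| remark | the very flask that is asked about, followed so far | run made earlier |  |
| time |  |  | 8.0 h |

| run | time / min | target / % | substrate / % |
|---|---|---|---|
| summer | 30.0 | 12.0 | 84.9 |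
| summer | 90.0 | 17.1 | 81.3 |
| summer | 180 | 19.6 | 78.8 |
| summer | 300 | 21.0 | 77.3 |
| summer | 360 | 22.4 | 74.7 |
| noon | 30.0 | 15.9 | 81.6 |
| noon | 90.0 | 18.3 | 79.4 |
| noon | 180 | 21.7 | 74.8 |
| noon | 300 | 21.4 | 71.6 |
| noon | 360 | 23.6 | 72.6 |

(each reading ± 1 percentage point)

- teal: at 8.0 h take out 90% of the target then present, then wait 15 h
- ochre: at 8.0 h raise the temperature by 25 K, then wait 15 h
- amber: at 8.0 h add free catalyst, 100% of the amount charged, then wait 15 h
- red: change nothing and wait 15 h more

- solid, in amounts per volume of the solution: solid reagent
- what is taken out of target is counted as made
- at the start none of the solid reagent is in solution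
- additions bring no volume worth counting

- target, in percent of the substrate first charged, at 8.0 h
- the option that brings most further target ("none" if no option brings more than 2 percentage points) (teal / ochre / amber / red / none)
- target present, with what was taken out counted in, in percent of the substrate first charged, after amber
- target present, with what was taken out counted in, in percent of the substrate first charged, after red

I go through the given numbers first. The reading at 30.0 min does not enter my reckoning. The last reading passes its scatter straight into the answer at 8.0 h. Next I look at the bend of the tail. The summer target gains 2.5 percentage points from 90.0 min to 180 min, then 2.8 points from 180 min to 360 min. So in the summer readings similar gains go with equal ratios of time, not equal spans.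

I therefore define G, the target gained while time grows by a factor e: 3.8 points in the summer run. The noon run reads 3.8 points, so the temperature step does not show in G. The scatter puts about 1 point on G.

My first round gives 23.5% at 8.0 h. Putting that back as the new start, red adds 4 points and reaches 27.5%. Amber should start a fresh burst, and the first 90.0 min of the summer run made 17.1%, more than red adds. I choose amber.

The forecast says 23.5% (22.3% to 24.8%), amber, 41% (30% to 49%) after amber and 32% (26% to 38%) after red, on “Another 15 h of creep, slowing a little”. My red stands lower.

The flask gives 22.4%. The best option is amber, with 12 points against 4 points for ochre. Amber ends at 34.0% and red at 25.0%.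

    substrate + free catalyst ⇌ catalyst intermediate A (K = 33.0 /M, k = 61500 /M/s, Ea = 19.0 kJ/mol, ΔH = −30.0 kJ/mol)
    partner + catalyst intermediate A → catalyst intermediate B (k = 754 /M/s, Ea = 46.0 kJ/mol)
    catalyst intermediate B → free catalyst + target (k = 15.1 /s, Ea = 69.0 kJ/mol)
    partner + free catalyst + target → free catalyst + over-reaction product (k = 21900 /M²/s, Ea = 31.0 kJ/mol)
    solid reagent ⇌ partner, rate k5*(cs5 - [partner]) while solid is left; crystals form when [partner] > cs5 (solubility = 17.0 mM, k = 0.00572 /s)
    2 catalyst intermediate A → spent catalyst (k = 14000 /M/s, Ea = 26.0 kJ/mol)
    (constants at 80 °C)

In this flask half of the turnover of partner with catalyst intermediate A up to 8.0 h is done by 23.4 min, and at 480 min spent catalyst is 99.9% of the catalyst. From the result, G over red is 2.5 points, less than the 3.8 points I read. The same flask left ten times as long, to 4800 min, holds 27.6% target, which gives G = 2.3 points.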